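The readings were generated by integration from invented constants; scatter was added.

In the amber run at 10.0 d, 8.2% of the electrophile remains and the target stands at 24.5%. Electrophile leaves by two paths: nucleophile takes it and makes target, or target takes it and makes side product, which costs one target as well. So two amounts matter, the electrophile taken by nucleophile and the electrophile taken by target, and the balance gives their ratio without a reading of side product. This ratio, the split (a selectivity factor), is the part reacted plus target over the part reacted minus target.

| setting | amber | ochre | grey | flask |
|---|---|---|---|---|
| electrophile | 0.084 M | 0.13 M | 0.060 M | 0.060 M |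
| nucleophile | 0.063 M | 0.063 M | 0.13 M | 0.0630 M |
| free base | 0.18 M | 0.18 M | 0.18 M | 0.180 M |
| remark | run made earlier | run made earlier | run made earlier |  |
| time |  |  |  | 10 d |

- amber (time / d: electrophile / %, target / %): 0.833: 58.4, 30.5; 2.50: 32.7, 32.4; 5.00: 20.2, 29.1; 8.00: 12.0, 26.0; 10.0: 8.2, 24.5
- ochre (time / d: electrophile / %, target / %): 0.833: 64.8, 21.4; 1.67: 52.4, 18.5; 3.00: 42.1, 15.9; 5.00: 29.7, 11.7; 10.0: 20.8, 6.6
- grey (time / d: electrophile / %, target / %): 2.08: 7.1, 75.2; 4.00: 3.2, 75.4; 6.00: 1.4, 76.3; 8.00: 0, 76.6; 10.0: 0, 76.7

(readings scatter by 1 percentage point)

- percentages count the electrophile that a species holds: one side product counts as two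
- acid set free is meant together with its idle adduct
- reactions considered so far: nucleophile + acid set free <-> protonated nucleophile; electrophile + nucleophile -> acid set free + target; acid set free + free base <-> salt of the base; acid set free + free base <-> idle adduct; electrophile + target -> side product
- the earlier runs do not show how much of nucleophile is bound; that part of a forecast is a guess

* part of the electrophile that has reacted at 10 d
* share of the unused nucleophile that is free and not bound as protonated nucleophile, at 10 d

Amber gives a split of 1.73 and grey 7.58. In logarithms, against charged [nucleophile]/[electrophile], the line through them has a slope, the split exponent, of 1.39. At the ratio of 1.05 in this flask, we reckon a split of 2.76 at 10 d.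

The forecast gives 94% reacted and 32% free, holding that “protonated nucleophile competes well with the base”.

The flask gives 96.1% reacted and 25.8% free, so the forecast's share stands 6.2 percentage points high.

    nucleophile + acid set free ⇌ protonated nucleophile, settled at all times (K = 7500 /M)
    electrophile + nucleophile → acid set free + target (k = 2.10 × 10⁻⁴ /M/s)
    acid set free + free base ⇌ salt of the base, settled at all times (K = 420 /M)
    acid set free + free base ⇌ idle adduct, settled at all times (K = 24.0 /M)
    electrophile + target → side product (k = 6.20 × 10⁻⁵ /M/s)

The flask's split at 10.0 d comes to 2.70, against our 2.76. For a neighbouring flask, the same but for 0.024 M of electrophile, the exponent gives 9.91, and its target and side product at 10.0 d give 11.5. At 0.598 d the flask's electrophile goes faster by nucleophile than by target, their ratio being 4.7. At 10.0 d that ratio is 0.69.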